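**Retrosynthetic overview** (numbering of the target as a cyclohepta[b]furan: O1, C2 lactone C=O, C3 =CH2, C3a, C4, C5 C=O, C6 Me, C7 OH/crotonoyl, C8 O-isovalerate, C8a)

1. Late stage: the Z-crotonoyl group comes from a propargylic silyl ether on C7 (Lindlar, oxidation); the lactone ring and the C8 ester come together from a cis C8/C8a diol by Prévost-type opening of a dioxolanylium ion (inversion at C8a); the C2/C3 unit is put on C3a by Michael/Horner–Wadsworth–Emmons reaction of a C3a=C4 enone.
2. That enone and the C7–O bond arise by Ferrier-type opening of an oxygen bridge between C3a and C7; the C5 oxygen and the C6 methyl come from an α-methoxy enone (cuprate addition, enol triflate reduction).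
3. Key disconnection: C3a–C8a and C7–C8, made together by a (5+2) cycloaddition of a kojic acid-derived 4-methoxy-3-oxidopyrylium ylide (C3a, C4, C5, C6, C7 and the bridging O) with vinylene carbonate (C8, C8a and both their oxygens).
4. Enabling feature: the tertiary C7–OH and C3a are the two ends of the segment C3a–C4–C5(=O)–C6–C7, both β to the C5 ketone, so the carbocycle is a latent 8-oxabicyclo[3.2.1]octan-3-one (O bridging C7 and C3a) whose two-carbon bridge C8–C8a is vicinally dioxygenated. This is the retron of an oxidopyrylium–enediol cycloadduct.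
5. Ring order: pyranone (kojic acid) → cycloheptane with oxa bridge (step 6) → bridge opened to the monocyclic cycloheptenone (step 10) → γ-lactone (step 14).

Key step: step 6

Assumption (chemistry): the sense of facial induction by the silyloxy stereocentre in step 6 is taken from the A(1,3)-strain model; this carbinol centre is destroyed in step 17, so the antipodal ligand would be used in step 3 if the induction proved opposite.

**Route**

Step 1
Reactants: 1 kojic acid
Product: 2 2-(hydroxymethyl)-5-[(4-methoxyphenyl)methoxy]-4H-pyran-4-one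
Conditions: PMBCl, K2CO3, DMF, 60 °C
Reagents that add atoms: 4-methoxybenzyl chloride, COc1ccc(CCl)cc1
Why: Williamson etherification in which the acidic enolic 5-OH (a vinylogous carboxylic acid) is alkylated selectively while the primary alcohol stays free.

Step 2
Reactants: 2 PMB ether of kojic acid
Product: 3 5-[(4-methoxyphenyl)methoxy]-4-oxo-4H-pyran-2-carbaldehyde
Conditions: MnO2 (activated), CH2Cl2, rt
Reagents that add atoms: none
Why: MnO2 oxidation of an allylic-type primary alcohol (the carbinol is attached to the pyranone C=C) should stop at the aldehyde.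

Step 3
Reactants: 3 pyranone aldehyde; 4 propyne
Product: 5 2-[(1R)-1-hydroxybut-2-yn-1-yl]-5-[(4-methoxyphenyl)methoxy]-4H-pyran-4-one
Conditions: propyne (excess), Me2Zn, ProPhenol ligand (20 mol %, the enantiomer that gives the R carbinol), Ph3PO (cat.), toluene, 0 °C
Reagents that add atoms: propyne 4, CC#C
Why: ProPhenol–zinc-catalysed enantioselective alkynylation of an unsaturated aldehyde, in which the chiral dinuclear zinc complex delivers the propynyl group to one face of the formyl group and sets the R carbinol.

Step 4
Reactants: 5 propargylic alcohol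
Product: 6 2-[(1R)-1-(tert-butyldimethylsilyloxy)but-2-yn-1-yl]-5-[(4-methoxyphenyl)methoxy]-4H-pyran-4-one
Conditions: TBSCl, imidazole, DMF, rt
Reagents that add atoms: tert-butyldimethylsilyl chloride, CC(C)(C)[Si](C)(C)Cl
Why: Standard imidazole-promoted silylation of the secondary alcohol, which leaves the configuration untouched.

Step 5
Reactants: 6 TBS ether
Product: 7 2-[(1R)-1-(tert-butyldimethylsilyloxy)but-2-yn-1-yl]-5-hydroxy-4H-pyran-4-one
Conditions: TFA, Et3SiH, CH2Cl2, 0 °C
Reagents that add atoms: none
Why: Acidolysis of the 4-methoxybenzyl enol ether with reductive capture of the benzyl cation by Et3SiH frees the 5-OH needed for ylide formation, and the TBS ether on the electron-poor carbinol should survive the brief exposure.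

Step 6
Reactants: 7 5-hydroxypyranone; 8 vinylene carbonate
Product: 11 endo cycloadduct: 3-methoxy-8-oxabicyclo[3.2.1]oct-3-en-2-one with the (1R)-1-(TBS-oxy)but-2-ynyl group on the bridgehead remote from the ketone (future C7) and a cyclic carbonate cis-fused on the two-carbon bridge (C8/C8a) anti to the oxygen bridge, via pyrylium triflate 9 (not isolated), via oxidopyrylium ylide 10 (not isolated)
Conditions: MeOTf, CH2Cl2, rt; then 8 (10 equiv), PhNMe2, ClCH2CH2Cl, 60 °C
Reagents that add atoms: methyl triflate, COS(=O)(=O)C(F)(F)F; vinylene carbonate 8, O=C1OC=CO1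
Why: MeOTf O-methylates the pyranone carbonyl to the 3-hydroxypyrylium salt 9 and the amine base gives the 4-methoxy-3-oxidopyrylium ylide 10, whose five-carbon 4π unit (future C3a, C4, C5, C6, C7) adds through the two carbons flanking the ring oxygen to the alkene of 8 in a concerted, suprafacial (5+2) cycloaddition; the closest known reaction type is the oxidopyrylium–alkene cycloaddition of kojic acid-derived ylides. Both new rings, the seven-membered carbocycle and the oxolane that holds the former pyran oxygen as a bridge, are closed in this single cycloaddition event by the C3a–C8a and C7–C8 bonds, and the carbonate ring is carried in intact. C8 and C8a receive their oxygens cis because the Z alkene reacts suprafacially, and anti to the oxygen bridge because the endo transition state avoids lone-pair repulsion between the carbonate and the ring oxygen and gains secondary overlap with the oxidoenone; C3a is fixed by the bridge geometry. The absolute sense is set by the R silyloxy stereocentre: in the rotamer of lowest A(1,3) strain (carbinol C–H in the ring plane next to the ring C–H) the OTBS group covers one face and the slim propynyl group the other, so 8 adds anti to OTBS and C7 is formed in the required configuration, the minor diastereomer being separable. The step needs endo and facial selectivity, secured as described, and chemoselectivity over ylide dimerisation, secured by the excess of 8 and the thermal reversibility of the dimer; regiochemistry does not arise because 8 is symmetric.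

Step 7
Reactants: 11 endo cycloadduct
Product: 12 enol triflate: the former ketone carbon (future C4) carries OTf, the adjacent carbon (future C5) keeps OMe, and the new methyl group on the future C6 is syn to the oxygen bridge
Conditions: CuI, MeLi (2 equiv), Et2O/THF, −78 to −40 °C; then PhNTf2, −78 to 0 °C
Reagents that add atoms: lithium dimethylcuprate, [Li+].C[Cu-]C; N-phenyl-bis(trifluoromethanesulfonimide), O=S(=O)(N(c1ccccc1)S(=O)(=O)C(F)(F)F)C(F)(F)F
Why: Cuprate conjugate addition to the α-methoxy enone and O-triflation of the regiodefined enolate; the methyl group enters from the exo face (syn to the oxygen bridge) because the endo face is covered by the carbonate ring, which sets C6.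

Step 8
Reactants: 12 enol triflate
Product: 13 methyl enol ether: 3-methoxy-4-methyl-8-oxabicyclo[3.2.1]oct-2-ene with the substituents and configurations of 12 and H in place of OTf
Conditions: Pd(OAc)2 (5 mol %), PPh3, HCO2H, Bu3N, DMF, 60 °C
Reagents that add atoms: none
Why: Palladium-catalysed formate reduction of the enol triflate (hydride transfer to the alkenylpalladium intermediate) removes the oxygen at the future C4 and leaves the enol ether that carries the C5 oxygen.

Step 9
Reactants: 13 methyl enol ether
Product: 14 endo cis-diol: 13 with the carbonate replaced by two hydroxyl groups (future C8 and C8a) anti to the oxygen bridge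
Conditions: K2CO3 (0.2 equiv), MeOH, 0 °C
Reagents that add atoms: none
Why: Base-catalysed transesterification of the five-membered carbonate with methanol frees the diol at a stage that holds no base-sensitive stereocentre or acceptor.

Step 10
Reactants: 14 endo cis-diol
Product: 16 cycloheptenone: C5 ketone conjugated with C3a=C4, triethylsilyloxy groups on C8a and C8 (cis, on the face opposite to the C7 oxygen) and on C7, C6 methyl cis to the C7 oxygen, C7 bearing the (1R)-1-(TBS-oxy)but-2-ynyl group, via bis-TES ether 15 (not isolated)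
Conditions: TESOTf (3.5 equiv), 2,6-di-tert-butyl-4-methylpyridine, CH2Cl2, −78 to −30 °C; then aq. NaHCO3, THF, 0 °C
Reagents that add atoms: triethylsilyl triflate, CC[Si](CC)(CC)OS(=O)(=O)C(F)(F)F; water, O
Why: After O-silylation of the diol, silylation of the bridging oxygen triggers a Ferrier-type ionisation in which the enol ether expels the allylic C3a–O bond, and hydrolysis of the 1-methoxyallyl cation gives the enone and leaves the bridge oxygen as the C7 silyl ether; the enol ether fixes the regiochemistry and the hindered base avoids proton loss from C6.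

Step 11
Reactants: 16 cycloheptenone; 17 tert-butyl (diethoxyphosphoryl)acetate
Product: 19 tert-butyl acrylate: 16 with C3a saturated and carrying the 1-(tert-butoxycarbonyl)vinyl group cis to the C7 oxygen and trans to the C8a silyloxy group, via phosphonate adduct 18 (not isolated)
Conditions: NaH, THF, 0 °C to rt; then (CH2O)n, rt
Reagents that add atoms: 17, CCOP(=O)(OCC)CC(=O)OC(C)(C)C; formaldehyde (from paraformaldehyde), C=O
Why: Michael addition of the phosphonoacetate anion, proton transfer to the phosphonate carbanion and Horner–Wadsworth–Emmons olefination with formaldehyde; the nucleophile adds to C3a anti to the adjacent C8a silyloxy group, which sets C3a.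

Step 12
Reactants: 19 tris-TES acrylate
Product: 20 diol: 19 with free hydroxyl groups on C8 and C8a, the tertiary C7–OTES and the TBS ether retained
Conditions: HF·pyridine, pyridine, THF, 0 °C
Reagents that add atoms: none
Why: Buffered HF·pyridine should cleave the two secondary TES ethers faster than the hindered tertiary TES ether and the TBS ether, following the usual rate order of silyl ether cleavage.

Step 13
Reactants: 21 3-methylbutanenitrile
Product: 23 1,1,1-trimethoxy-3-methylbutane (trimethyl orthoisovalerate), via imidate hydrochloride 22 (not isolated)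
Conditions: HCl (g), MeOH (1.1 equiv), Et2O, 0 °C; then MeOH (excess), hexane, rt
Reagents that add atoms: methanol, CO
Why: Pinner reaction, in which HCl-mediated addition of methanol to the nitrile gives the imidate salt and its alcoholysis gives the orthoester.

Step 14
Reactants: 20 diol; 23 trimethyl orthoisovalerate
Product: 26 bis-silyl lactone: the target skeleton with the cis-fused α-methylene lactone and the C8 isovalerate in place, C7–OTES and the (1R)-1-(TBS-oxy)but-2-ynyl group on C7, via cyclic orthoester 24 (not isolated), via dioxolanylium triflate 25 (not isolated)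
Conditions: 23 (3 equiv), PPTS (5 mol %), 5 Å molecular sieves, CH2Cl2, rt; then TMSOTf, 2,6-di-tert-butyl-4-methylpyridine, −78 to 0 °C
Reagents that add atoms: 23, COC(OC)(OC)CC(C)C
Why: Orthoester exchange with the cis diol and methoxide abstraction give the 2-isobutyl-1,3-dioxolan-2-ylium ion, which is opened in a Prévost-type anti displacement at C8a (5-exo-tet, inversion) by the carbonyl oxygen of the neighbouring tert-butyl ester with loss of isobutene; this closes the cis-fused lactone, brings C8a to its final configuration and leaves the acyl group on C8 with retention.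

Step 15
Reactants: 26 bis-silyl lactone
Product: 27 propargylic diol: 26 with free tertiary C7–OH and free (1R)-1-hydroxybut-2-ynyl group
Conditions: HF·pyridine, THF, 0 °C to rt
Reagents that add atoms: none
Why: Fluoride-mediated desilylation under non-basic conditions should remove the tertiary TES and the secondary TBS ether and spare the lactone, the ester and the exocyclic alkene.

Step 16
Reactants: 27 propargylic diol
Product: 28 Z-allylic alcohol: 27 with the (1R,2Z)-1-hydroxybut-2-enyl group on C7
Conditions: H2 (1 atm), Pd/CaCO3 poisoned with Pb(OAc)2 (Lindlar catalyst), quinoline, EtOAc, rt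
Reagents that add atoms: none
Why: Lindlar semi-hydrogenation adds H2 syn to the alkyne on the poisoned palladium surface to give the Z alkene, and the conjugated exocyclic alkene is expected to react much more slowly.

Step 17
Reactants: 28 Z-allylic alcohol
Product: 29 target, (3aS,6R,7S,8S,8aR)-7-[(2Z)-but-2-enoyl]-7-hydroxy-6-methyl-3-methylidene-2,5-dioxooctahydro-2H-cyclohepta[b]furan-8-yl 3-methylbutanoate
Conditions: Dess–Martin periodinane, NaHCO3, CH2Cl2, 0 °C
Reagents that add atoms: none
Why: Dess–Martin oxidation of the secondary allylic alcohol under buffered conditions should give the enone with the Z geometry and the tertiary alcohol intact, and it removes the sacrificial carbinol stereocentre.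

**Compound list**

1 | kojic acid, 5-hydroxy-2-(hydroxymethyl)-4H-pyran-4-one | OCC1=CC(=O)C(O)=CO1 | starting material
2 | 2-(hydroxymethyl)-5-[(4-methoxyphenyl)methoxy]-4H-pyran-4-one | OCC1=CC(=O)C(OCc2ccc(OC)cc2)=CO1 | intermediate
3 | 5-[(4-methoxyphenyl)methoxy]-4-oxo-4H-pyran-2-carbaldehyde | O=CC1=CC(=O)C(OCc2ccc(OC)cc2)=CO1 | intermediate
4 | propyne | CC#C | starting material
5 | 2-[(1R)-1-hydroxybut-2-yn-1-yl]-5-[(4-methoxyphenyl)methoxy]-4H-pyran-4-one | CC#C[C@@H](O)C1=CC(=O)C(OCc2ccc(OC)cc2)=CO1 | intermediate
6 | 2-[(1R)-1-(tert-butyldimethylsilyloxy)but-2-yn-1-yl]-5-[(4-methoxyphenyl)methoxy]-4H-pyran-4-one | CC#C[C@@H](O[Si](C)(C)C(C)(C)C)C1=CC(=O)C(OCc2ccc(OC)cc2)=CO1 | intermediate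
7 | 2-[(1R)-1-(tert-butyldimethylsilyloxy)but-2-yn-1-yl]-5-hydroxy-4H-pyran-4-one | CC#C[C@@H](O[Si](C)(C)C(C)(C)C)C1=CC(=O)C(O)=CO1 | intermediate
8 | vinylene carbonate, 1,3-dioxol-2-one | O=C1OC=CO1 | starting material
9 | 3-hydroxy-4-methoxy-6-[(1R)-1-(TBS-oxy)but-2-yn-1-yl]pyrylium triflate | CC#C[C@@H](O[Si](C)(C)C(C)(C)C)c1cc(OC)c(O)c[o+]1.[O-]S(=O)(=O)C(F)(F)F | intermediate
10 | 4-methoxy-6-[(1R)-1-(TBS-oxy)but-2-yn-1-yl]pyrylium-3-olate | CC#C[C@@H](O[Si](C)(C)C(C)(C)C)c1cc(OC)c([O-])c[o+]1 | intermediate
11 | endo cycloadduct: 3-methoxy-8-oxabicyclo[3.2.1]oct-3-en-2-one, (1R)-1-(TBS-oxy)but-2-ynyl on the bridgehead remote from the ketone, cyclic carbonate cis-fused on the two-carbon bridge anti to the oxygen bridge | O=C1C(OC)=C[C@]2([C@H](O[Si](C)(C)C(C)(C)C)C#CC)O[C@H]1[C@@H]1OC(=O)O[C@H]21 | intermediate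
12 | enol triflate of the methyl adduct of 11, methyl syn to the oxygen bridge | FC(F)(F)S(=O)(=O)OC1=C(OC)[C@H](C)[C@]2([C@H](O[Si](C)(C)C(C)(C)C)C#CC)O[C@H]1[C@@H]1OC(=O)O[C@H]21 | intermediate
13 | methyl enol ether: 12 with H in place of OTf | C1=C(OC)[C@H](C)[C@]2([C@H](O[Si](C)(C)C(C)(C)C)C#CC)O[C@H]1[C@@H]1OC(=O)O[C@H]21 | intermediate
14 | endo cis-diol: 13 with two OH groups in place of the carbonate, anti to the oxygen bridge | C1=C(OC)[C@H](C)[C@]2([C@H](O[Si](C)(C)C(C)(C)C)C#CC)O[C@H]1[C@H](O)[C@@H]2O | intermediate
15 | bis(triethylsilyl) ether of 14 | C1=C(OC)[C@H](C)[C@]2([C@H](O[Si](C)(C)C(C)(C)C)C#CC)O[C@H]1[C@H](O[Si](CC)(CC)CC)[C@@H]2O[Si](CC)(CC)CC | intermediate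
16 | cycloheptenone: C5 ketone, C3a=C4 alkene, OTES on C8a, C8 and C7, C6 methyl, (1R)-1-(TBS-oxy)but-2-ynyl on C7 | O=C1C=C[C@H](O[Si](CC)(CC)CC)[C@H](O[Si](CC)(CC)CC)[C@](O[Si](CC)(CC)CC)([C@H](O[Si](C)(C)C(C)(C)C)C#CC)[C@H]1C | intermediate
17 | tert-butyl (diethoxyphosphoryl)acetate | CCOP(=O)(OCC)CC(=O)OC(C)(C)C | starting material
18 | phosphonate Michael adduct at C3a (mixture at the phosphonate carbon) | O=C1C[C@@H](C(C(=O)OC(C)(C)C)P(=O)(OCC)OCC)[C@H](O[Si](CC)(CC)CC)[C@H](O[Si](CC)(CC)CC)[C@](O[Si](CC)(CC)CC)([C@H](O[Si](C)(C)C(C)(C)C)C#CC)[C@H]1C | intermediate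
19 | tert-butyl acrylate: C3a carries the 1-(tert-butoxycarbonyl)vinyl group, tris-TES | O=C1C[C@@H](C(=C)C(=O)OC(C)(C)C)[C@H](O[Si](CC)(CC)CC)[C@H](O[Si](CC)(CC)CC)[C@](O[Si](CC)(CC)CC)([C@H](O[Si](C)(C)C(C)(C)C)C#CC)[C@H]1C | intermediate
20 | C8/C8a cis-diol of 19, C7–OTES retained | O=C1C[C@@H](C(=C)C(=O)OC(C)(C)C)[C@H](O)[C@H](O)[C@](O[Si](CC)(CC)CC)([C@H](O[Si](C)(C)C(C)(C)C)C#CC)[C@H]1C | intermediate
21 | 3-methylbutanenitrile | CC(C)CC#N | starting material
22 | methyl 3-methylbutanimidate hydrochloride | COC(=[NH2+])CC(C)C.[Cl-] | intermediate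
23 | 1,1,1-trimethoxy-3-methylbutane | COC(OC)(OC)CC(C)C | intermediate
24 | cyclic orthoester of 20 (2-methoxy-2-isobutyl-1,3-dioxolane on C8/C8a, mixture at the orthoester carbon) | O=C1C[C@@H](C(=C)C(=O)OC(C)(C)C)[C@@H]2OC(CC(C)C)(OC)O[C@@H]2[C@](O[Si](CC)(CC)CC)([C@H](O[Si](C)(C)C(C)(C)C)C#CC)[C@H]1C | intermediate
25 | 2-isobutyl-1,3-dioxolan-2-ylium triflate on C8/C8a | O=C1C[C@@H](C(=C)C(=O)OC(C)(C)C)[C@@H]2OC(CC(C)C)=[O+][C@@H]2[C@](O[Si](CC)(CC)CC)([C@H](O[Si](C)(C)C(C)(C)C)C#CC)[C@H]1C.[O-]S(=O)(=O)C(F)(F)F | intermediate
26 | bis-silyl lactone: target skeleton with C7–OTES and (1R)-1-(TBS-oxy)but-2-ynyl on C7 | C=C1C(=O)O[C@@H]2[C@H]1CC(=O)[C@H](C)[C@@](O[Si](CC)(CC)CC)([C@H](O[Si](C)(C)C(C)(C)C)C#CC)[C@H]2OC(=O)CC(C)C | intermediate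
27 | propargylic diol: C7–OH and (1R)-1-hydroxybut-2-ynyl on C7 | C=C1C(=O)O[C@@H]2[C@H]1CC(=O)[C@H](C)[C@@](O)([C@H](O)C#CC)[C@H]2OC(=O)CC(C)C | intermediate
28 | Z-allylic alcohol: (1R,2Z)-1-hydroxybut-2-enyl on C7 | C=C1C(=O)O[C@@H]2[C@H]1CC(=O)[C@H](C)[C@@](O)([C@H](O)/C=C\C)[C@H]2OC(=O)CC(C)C | intermediate
29 | (3aS,6R,7S,8S,8aR)-7-[(2Z)-but-2-enoyl]-7-hydroxy-6-methyl-3-methylidene-2,5-dioxooctahydro-2H-cyclohepta[b]furan-8-yl 3-methylbutanoate | C=C1C(=O)O[C@@H]2[C@H]1CC(=O)[C@H](C)[C@@](O)(C(=O)/C=C\C)[C@H]2OC(=O)CC(C)C | target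

**Summary**

Total step count: 17. Longest linear sequence: 16 steps (steps 1–12 and 14–17; step 13 makes the orthoester separately).

**Steps most likely to fail**

Step 6. What may go wrong: 8 may add in the exo orientation (carbonate syn to the oxygen bridge), which puts both C–O bonds on the wrong face for the later retention at C8 and inversion at C8a. The fallback sets the two carbinol centres by substrate-controlled reduction instead of by the cycloaddition topology. It sets out from 7: the cycloaddition is run as in step 6 and the exo cycloadduct F1 is taken through the conditions of steps 7 and 8 to the exo enol triflate F2 and the exo methyl enol ether F3. K2CO3 in MeOH gives the exo cis-diol F4, and Dess–Martin periodinane with pyridine gives the 1,2-diketone F5. NaBH4 in MeOH at −78 °C should deliver hydride to both carbonyl groups from the open face next to the oxygen bridge and give the endo cis-diol 14, where the route is rejoined.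

Step 14. What may go wrong: the dioxolanylium ion may be captured at its central carbon (giving cis hydroxy esters), or acyl transfer may close the lactone with retention at C8a, instead of the SN2 opening. The fallback uses a sulfonate displacement and sets out from 20. MsCl with 2,4,6-collidine at −20 °C should sulfonylate the less hindered C8a–OH to give the mesylate F6, and isovaleric anhydride with DMAP acylates the C8–OH to give the mesylate ester F7. TMSOTf with 2,6-lutidine and aqueous work-up cleaves the tert-butyl ester to the carboxylic acid F8. Cs2CO3 in DMF at 40 °C then lets the carboxylate displace the mesylate (5-exo-tet, inversion) to give 26.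

Step 10. What may go wrong: the enol ether may be protonated at carbon (giving the closed bridged ketone), or the cation may lose the proton at C6 and erase the methyl stereocentre. The fallback opens the bridge through the ketone enolate and sets out from 14. TESCl with imidazole gives 15 as an isolated compound, and oxalic acid on wet silica hydrolyses the enol ether to the bridged ketone F9. LDA and TESCl at −78 °C form the less substituted silyl enol ether F10, and catalytic TESOTf then opens the bridge by β-elimination of the bridging oxygen (the established opening of 8-oxabicyclo[3.2.1]octan-3-ones through their silyl enol ethers). Bicarbonate work-up gives 16.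

**Further compounds**

F1 | step 6 | exo cycloadduct, carbonate syn to the oxygen bridge | O=C1C(OC)=C[C@]2([C@H](O[Si](C)(C)C(C)(C)C)C#CC)O[C@H]1[C@H]1OC(=O)O[C@@H]21
F2 | step 6 | exo enol triflate | FC(F)(F)S(=O)(=O)OC1=C(OC)[C@H](C)[C@]2([C@H](O[Si](C)(C)C(C)(C)C)C#CC)O[C@H]1[C@H]1OC(=O)O[C@@H]21
F3 | step 6 | exo methyl enol ether | C1=C(OC)[C@H](C)[C@]2([C@H](O[Si](C)(C)C(C)(C)C)C#CC)O[C@H]1[C@H]1OC(=O)O[C@@H]21
F4 | step 6 | exo cis-diol | C1=C(OC)[C@H](C)[C@]2([C@H](O[Si](C)(C)C(C)(C)C)C#CC)O[C@H]1[C@@H](O)[C@H]2O
F5 | step 6 | 1,2-diketone on the two-carbon bridge | C1=C(OC)[C@H](C)[C@]2([C@H](O[Si](C)(C)C(C)(C)C)C#CC)O[C@H]1C(=O)C2=O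
F6 | step 14 | C8a mesylate of 20 | O=C1C[C@@H](C(=C)C(=O)OC(C)(C)C)[C@H](OS(C)(=O)=O)[C@H](O)[C@](O[Si](CC)(CC)CC)([C@H](O[Si](C)(C)C(C)(C)C)C#CC)[C@H]1C
F7 | step 14 | C8a mesylate C8 isovalerate | O=C1C[C@@H](C(=C)C(=O)OC(C)(C)C)[C@H](OS(C)(=O)=O)[C@H](OC(=O)CC(C)C)[C@](O[Si](CC)(CC)CC)([C@H](O[Si](C)(C)C(C)(C)C)C#CC)[C@H]1C
F8 | step 14 | acrylic acid from F7 | O=C1C[C@@H](C(=C)C(O)=O)[C@H](OS(C)(=O)=O)[C@H](OC(=O)CC(C)C)[C@](O[Si](CC)(CC)CC)([C@H](O[Si](C)(C)C(C)(C)C)C#CC)[C@H]1C
F9 | step 10 | bridged ketone, 8-oxabicyclo[3.2.1]octan-3-one with bis-TES diol | C1C(=O)[C@H](C)[C@]2([C@H](O[Si](C)(C)C(C)(C)C)C#CC)O[C@H]1[C@H](O[Si](CC)(CC)CC)[C@@H]2O[Si](CC)(CC)CC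
F10 | step 10 | triethylsilyl enol ether of F9 on the unsubstituted side | C1=C(O[Si](CC)(CC)CC)[C@H](C)[C@]2([C@H](O[Si](C)(C)C(C)(C)C)C#CC)O[C@H]1[C@H](O[Si](CC)(CC)CC)[C@@H]2O[Si](CC)(CC)CC
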